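## The problem

Mollicellin A (23) is a depsidone: ring A and ring B are held together by a diaryl ether (a5–O–b6) and an ester (a6–C(=O)–O–b1) in a seven-membered dibenzo[b,e][1,4]dioxepin-11-one, and a 2,2-dimethyl-2,3-dihydropyran-4-one is fused across b3 (ring oxygen) and b4 (ketone carbon). The molecule has no stereocentre, so nothing has to be set or relayed in three dimensions. The difficulty is regiochemical: ring A carries five different substituents and ring B is substituted at every carbon except b2. The hardest bond to make by coupling is the diaryl ether, because a5 is flanked by the formyl-bearing a4 and the carboxyl-bearing a6, and b6 by the lactone oxygen at b1 and the methyl-bearing b5. Three functions limit the choice of reagents: the seven-membered aryl ester opens with hydroxide, alkoxide or amines, the a4 aldehyde next to a free phenol would not survive hydrogenolysis or organometallic reagents, and the chromanone can open by retro-oxa-Michael reaction in base. The lactone is therefore closed late, everything after it is acidic or neutral, and the aldehyde comes last. A short route is possible because a1–a4 of ring A (C-methyl, C–H, C–O, C–H before formylation) are C6, C5, C4 and C3 of triacetic acid lactone 12, while the a5–a6 pair (ether oxygen next to carboxyl carbon) is the two-carbon unit of an aryloxypropiolate. Ring A can thus be built around the ether, and ring B has the pattern of aldehyde 1 with the formyl carbon exchanged for oxygen.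

## Retrosynthesis

**23 to 21 (a4–CHO bond).** The formyl group is removed first. Carried earlier, it would not survive the hydrogenolysis and it would have to pass through the strongly acidic annulation. Once the chromanone ketone is in place, ring B is deactivated and the only free phenol left is a3–OH. Precursor 21 is one carbon simpler. The forward step must formylate ortho to a3–OH at a4, not at a2.

**21 to 18 and 19 (b4–C(=O) and b3–O–C(CH3)2 bonds).** The pyranone ring is taken off as 3-methylbut-2-enoic acid 19. Carrying the ketone from the start is ruled out by the alkyllithium step that makes the alkyne. Building it after the lactone uses the b3 hydroxyl that the global deprotection frees anyway. Precursor 18 is a tricyclic diphenol. The forward step must acylate ring B at b4 (not b2, and not ring A) and then close the ring by oxa-Michael addition.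

**18 to 16 (ester C(=O)–O(b1)).** Opening the lactone gives hydroxy acid 16. Closing this bond is simpler than closing the ether at this stage: only the b1 hydroxyl can reach the activated carboxyl, and both ortho positions of the phenoxy ring are blocked, so no xanthone can form. The forward step needs activation of a di-ortho-substituted benzoic acid without base.

**16 to 15 (four O–benzyl bonds).** All four hydroxyl functions are masked as benzyl groups. One hydrogenolysis then frees the acid and the three phenols, and benzyl tolerates the alkyllithium and the heat of the earlier steps.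

**15 to 13 and 11 (a4–a5 and a1–a6).** This is the central cut. Ring A is split into pyrone 13 (a1–a4) and the alkyne carbons of aryloxypropiolate 11 (a5, a6). The neighbouring option, an Ullmann or palladium coupling of two finished rings, has to force the ether between two doubly flanked carbons. Here the ether oxygen and the carboxyl are already on the alkyne, and the arene forms directly by cycloaddition and decarboxylative cycloreversion. The precursors are a one-step pyrone and a ring B alkynyl ether. The forward step needs one regiochemistry (carboxyl next to the methyl-bearing carbon) and a dienophile that survives the temperature.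

**11 to 7 and 8, then 7 to 5 and 6.** The alkyne–carboxyl bond is cut to a lithium aryloxyacetylide and benzyl chloroformate 8. The acetylide comes from dichlorovinyl ether 7, whose two carbons are those of trichloroethylene 6 attached to phenol 5. This is the standard entry to aryl alkynyl ethers and needs only that the benzyl ethers tolerate the alkyllithium at low temperature.

**5 to 3 to 1 (b6–O bond).** The phenol oxygen at b6 is introduced by Baeyer–Villiger oxidation of aldehyde 3, the bis-benzyl ether of purchasable 1. The formyl group of 1 already marks b6. A route through a hydroxyquinone would need a selective mono-benzylation of a hydroquinone; this one has no selectivity question.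

**13 to 12.** Pyrone 13 is the O-benzyl ether of triacetic acid lactone 12.

## Roads not taken

**Alternative 1:** The cut falls on both bonds of the lactone carbonyl, a6–C(=O) and C(=O)–O(b1), so that carbon monoxide becomes the lactone carbon. The precursor is a finished diaryl ether, iodide A2, with the a6 iodide, a free b1 phenol, the chromanone and the a4 aldehyde in place and a3 as its methyl ether. In the forward step zerovalent palladium (from Pd(OAc)2 and a wide-bite-angle bisphosphine) inserts into the a6–I bond, CO inserts, and the b1 phenol captures the acylpalladium to give A1. Cleavage of the a3 methyl ether then ends the synthesis.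
- Merits: the base-sensitive lactone is the last ring formed, under nearly neutral conditions, and no hindered benzoic acid has to be activated. Chromanone and aldehyde arrive with the fragments, so the two late electrophilic substitutions of the chosen plan (steps 9 and 10) do not exist. In endgame regiocontrol this road is better.
- Weak points: the iodide sits between the a1 methyl and the a5 aryloxy group, which slows oxidative addition and CO insertion and invites reduction of the C–I bond. More seriously, A2 is a hexasubstituted iodoarene joined to a pentasubstituted ring through the doubly flanked ether. That ether must still be made by coupling two crowded rings, one of which carries an aldehyde and an iodide that interfere in copper or palladium chemistry.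
- Comparison: against the better endgame, the chosen plan makes the ether, the carboxyl carbon and the whole pattern of ring A in one thermal step with no metal-mediated coupling at a hindered carbon. Its price is two regiochemistry-dependent steps at the end.

**Alternative 2:** The ether oxygen is attached by simple alkylation of a ring A phenol to give aryloxy ketone A4, and ring B is then grown. With KOC(CH3)3 the aryloxy-bearing enolate carbon adds to a but-2-enoate ester (b6–b5), and the methyl ketone enolate closes onto the ester (b2–b3) to give the racemic trans dione A3.
- Merits: the troublesome ether is made by an SN2 reaction, the b5 methyl and b6 oxygen are placed without ambiguity, ring A can be bought as an orsellinic acid derivative, and the reagents are bulk chemicals. In cost and in certainty of the ether-forming step it beats the chosen plan.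
- Weak points: A3 is not aromatic. Two stereocentres are made only to be destroyed, and dehydrogenation of a 1,3-dione with an α-aryloxy group to the resorcinol needs conditions that suit neither the carboxyl group nor the electron-rich ring A. The annulation needs the more substituted enolate for the Michael step and the less substituted one for the Claisen step, with the phenol and acid masked.
- Comparison: after aromatisation the route stands where compound 16 stands, with lactonisation, chromanone annulation and formylation still ahead. It spends a redox-laden ring synthesis on a benzene ring whose pattern is available from 1. The chosen plan forms its arene at the right oxidation level and is shorter, though it pays for its ether with organolithium chemistry and a sensitive alkyne.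

**Alternative 3:** Four bonds of ring A are cut (a1–a6, a5–a6, a3–a4, a2–a3). The precursor is diazo ketoester A6: a 2-diazo-4-methyl-3-oxopent-4-enoate esterified to the b1 oxygen, with a silyloxymethyl-substituted alkynyl ether on the b6 oxygen. On irradiation nitrogen is lost and the isopropenyl group shifts (Wolff) to give a vinylketene, which adds [2+2] to the tethered alkynyl ether. 4π opening of the cyclobutenone and 6π closure then give phenol A5, closing ring A and the seven-membered ring together.
- Merits: it forms the most bonds of the four plans (two rings in one step), and the lactone never has to be closed from a hindered acid. The a4 carbon is carried in as a protected hydroxymethyl group, so the formylation regiochemistry of step 10 is replaced by desilylation and oxidation. In these respects it is the better design.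
- Weak points: an intramolecular version in which the [2+2] step must also form a seven-membered ring has no close analogy. The ketene is an acylketene, prone to dimerise or to react as an oxadiene. A6 combines an aryl ester of a diazo β-keto acid with an alkynyl ether that itself needs the dichlorovinyl ether and alkyllithium sequence, so the linear precursor synthesis is longer than that of 11. The chromanone must still be annulated onto a diphenol after debenzylation.
- Comparison: against the higher ambition, the chosen plan sets convergence (two fragments, each one to four steps from purchased material), a thermal key step that needs no photochemical equipment, and a cycloaddition type with broad precedent.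

Key step: step 6

Remark: aldehyde 1 is taken as the purchasable form of the ring B pattern; the only chiral species on the route, adduct 14 and chloro ether 22, are racemic transients drawn as one enantiomer.

## Steps

Step 1
Reactants: 1 2,4-dihydroxy-6-methylbenzaldehyde
Product: 3 2,4-bis(benzyloxy)-6-methylbenzaldehyde, via monobenzyl ether 2 (not isolated)
Conditions: BnBr (2.5 equiv), K2CO3, DMF, 60 °C
Reagents that add atoms: benzyl bromide, BrCc1ccccc1
Why: Williamson ether synthesis; the para hydroxyl (more acidic, not hydrogen-bonded) is alkylated first to 2, and the chelated ortho hydroxyl follows on warming with excess reagent.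

Step 2
Reactants: 3 2,4-bis(benzyloxy)-6-methylbenzaldehyde
Product: 5 2,4-bis(benzyloxy)-6-methylphenol, via aryl formate 4 (not isolated)
Conditions: mCPBA, CH2Cl2, 0 °C to rt; then K2CO3 (cat.), MeOH, rt
Reagents that add atoms: 3-chloroperoxybenzoic acid (mCPBA), O=C(OO)c1cccc(Cl)c1
Why: Baeyer–Villiger (Dakin-type) oxidation; the ortho,para-dialkoxyaryl group migrates in the Criegee intermediate to give formate 4, which is cleaved by transesterification to the phenol, while the benzyl ethers are inert.

Step 3
Reactants: 5 2,4-bis(benzyloxy)-6-methylphenol; 6 trichloroethylene
Product: 7 1,5-bis(benzyloxy)-2-{[(E)-1,2-dichloroethenyl]oxy}-3-methylbenzene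
Conditions: K2CO3, DMF, 70 °C
Reagents that add atoms: none
Why: Base-mediated addition of the phenoxide to dichloroacetylene formed in situ from 6; anti addition gives the (E)-dichlorovinyl ether, a standard preparation that tolerates di-ortho-substituted phenols.

Step 4
Reactants: 7 1,5-bis(benzyloxy)-2-{[(E)-1,2-dichloroethenyl]oxy}-3-methylbenzene; 8 benzyl chloroformate
Product: 11 benzyl 3-[2,4-bis(benzyloxy)-6-methylphenoxy]prop-2-ynoate, via chloroethynyl ether 9 (not isolated), via lithium acetylide 10 (not isolated)
Conditions: n-BuLi (2.2 equiv), THF, −78 to −40 °C; then cannulated into 8, THF, −78 °C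
Reagents that add atoms: none
Why: Dehydrochlorination gives chloroethynyl ether 9, chlorine–lithium exchange gives lithium aryloxyacetylide 10, and C-acylation of the acetylide by the chloroformate (kept in excess by inverse addition) gives the ynoate; the benzyl ethers are not metalated at this temperature.

Step 5
Reactants: 12 4-hydroxy-6-methyl-2H-pyran-2-one
Product: 13 4-(benzyloxy)-6-methyl-2H-pyran-2-one
Conditions: BnBr, K2CO3, DMF, 50 °C
Reagents that add atoms: benzyl bromide, BrCc1ccccc1
Why: O-alkylation of the vinylogous acid at the 4-oxygen, the usual entry to 4-alkoxy-2-pyrones; carbon 3 is only a minor site with K2CO3 in DMF.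

Step 6
Reactants: 13 4-(benzyloxy)-6-methyl-2H-pyran-2-one; 11 benzyl 3-[2,4-bis(benzyloxy)-6-methylphenoxy]prop-2-ynoate
Product: 15 benzyl 4-(benzyloxy)-2-[2,4-bis(benzyloxy)-6-methylphenoxy]-6-methylbenzoate, via bicyclic lactone adduct 14 (not isolated)
Conditions: 13 (3 equiv), toluene, BHT (cat.), 150 °C, sealed tube, argon
Reagents that add atoms: none
Why: The pyrone reacts as a diene across C3 and C6 with the alkyne in a thermal [4+2] cycloaddition to give 2-oxabicyclo[2.2.2]octadienone 14, which loses CO2 by retro-[4+2] and is aromatic at once. The closest known reaction type is the Diels–Alder/decarboxylation benzannulation of 2-pyrones with alkynoates and with heteroatom-substituted alkynes. Ring A closes by intermolecular cycloaddition, both σ bonds (a4–a5, a1–a6) forming in one asynchronous step, so no ring-size constraint applies. The two bridgehead stereocentres of 14 are fixed relative to each other by the bicycle and are erased on CO2 loss; 15 has none. The step needs one regiochemistry, and two polarisations secure it: pyrone C3, β to the benzyloxy group, is the nucleophilic diene terminus, and the aryloxy-bearing alkyne carbon is the electrophilic β-carbon of the ynoate. Read in the inverse sense, the ester-bearing alkyne carbon is the nucleophilic carbon of the alkynyl ether and pyrone C6 is the vinylogous acceptor position, which gives the same orientation with the carboxyl next to the methyl-bearing carbon. The aryl alkynyl ether has no β-hydrogen on oxygen and so cannot fragment to a ketene by retro-ene reaction at this temperature, and the pyrone is used in excess because the alkyne is the more valuable and more fragile partner.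

Step 7
Reactants: 15 benzyl 4-(benzyloxy)-2-[2,4-bis(benzyloxy)-6-methylphenoxy]-6-methylbenzoate
Product: 16 2-(2,4-dihydroxy-6-methylphenoxy)-4-hydroxy-6-methylbenzoic acid
Conditions: H2 (1 atm), Pd/C (10%), EtOAc/MeOH, rt
Reagents that add atoms: none
Why: Hydrogenolysis of one benzyl ester and three benzyl ethers; no other reducible group is present and the diaryl ether is inert.

Step 8
Reactants: 16 2-(2,4-dihydroxy-6-methylphenoxy)-4-hydroxy-6-methylbenzoic acid
Product: 18 3,8-dihydroxy-1,6-dimethyl-11H-dibenzo[b,e][1,4]dioxepin-11-one, via mixed anhydride 17 (not isolated)
Conditions: (CF3CO)2O, CH2Cl2 (0.01 M), 0 °C to rt; then aq. NaHCO3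
Reagents that add atoms: none
Why: Mixed-anhydride lactonisation; 17 ionises readily to a donor-stabilised aroyl cation that is trapped by the only hydroxyl within reach (b1) in a 7-exo-trig closure, xanthone formation is impossible because b1 and b5 are substituted, and transient aryl trifluoroacetates are cleaved in the bicarbonate work-up.

Step 9
Reactants: 18 3,8-dihydroxy-1,6-dimethyl-11H-dibenzo[b,e][1,4]dioxepin-11-one; 19 3-methylbut-2-enoic acid
Product: 21 deformyl-mollicellin A (tetracyclic chromanone–depsidone phenol), via hydroxyaryl enone 20 (not isolated)
Conditions: 19 (1.1 equiv), P2O5/MeSO3H (1:10 w/w), 70 °C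
Reagents that add atoms: none
Why: Acid-mediated chromanone annulation (Friedel–Crafts acylation or O-acylation/Fries shift, then 6-endo-trig oxa-Michael addition of the b3 hydroxyl to enone 20); ring B is the phenoxy-type ring with an unconjugated hydroxyl whereas both oxygens of ring A are conjugated to the protonated lactone carbonyl, and b4 (ortho to OH and methyl, para to the lactone oxygen) is favoured over b2 as in the C4 acylation of resorcinol monoesters.

Step 10
Reactants: 21 deformyl-mollicellin A
Product: 23 mollicellin A, via chloro ether 22 (not isolated)
Conditions: Cl2CHOMe, TiCl4, CH2Cl2, −10 to 0 °C; then 1 M HCl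
Reagents that add atoms: dichloromethyl methyl ether, COC(Cl)Cl; water, O
Why: Rieche formylation; TiCl4 binds the a3 phenoxide and delivers the electrophile ortho, and a4, between the phenoxide and the a5 ether oxygen, is the chelation-favoured and less hindered ortho site (as in formylation of orsellinate esters between their two oxygens), while ring B is deactivated by its ketone and hydrolysis of 22 gives the hydrogen-bonded salicylaldehyde.

## Compound list

1 | 2,4-dihydroxy-6-methylbenzaldehyde | Cc1cc(O)cc(O)c1C=O | starting material
2 | 4-(benzyloxy)-2-hydroxy-6-methylbenzaldehyde | Cc1cc(OCc2ccccc2)cc(O)c1C=O | intermediate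
3 | 2,4-bis(benzyloxy)-6-methylbenzaldehyde | Cc1cc(OCc2ccccc2)cc(OCc2ccccc2)c1C=O | intermediate
4 | 2,4-bis(benzyloxy)-6-methylphenyl formate | Cc1cc(OCc2ccccc2)cc(OCc2ccccc2)c1OC=O | intermediate
5 | 2,4-bis(benzyloxy)-6-methylphenol | Cc1cc(OCc2ccccc2)cc(OCc2ccccc2)c1O | intermediate
6 | trichloroethylene | ClC=C(Cl)Cl | starting material
7 | 1,5-bis(benzyloxy)-2-{[(E)-1,2-dichloroethenyl]oxy}-3-methylbenzene | Cc1cc(OCc2ccccc2)cc(OCc2ccccc2)c1O/C(Cl)=C\Cl | intermediate
8 | benzyl chloroformate | O=C(Cl)OCc1ccccc1 | starting material
9 | 1,5-bis(benzyloxy)-2-[(chloroethynyl)oxy]-3-methylbenzene | Cc1cc(OCc2ccccc2)cc(OCc2ccccc2)c1OC#CCl | intermediate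
10 | lithium [2,4-bis(benzyloxy)-6-methylphenoxy]acetylide | [Li]C#COc1c(C)cc(OCc2ccccc2)cc1OCc1ccccc1 | intermediate
11 | benzyl 3-[2,4-bis(benzyloxy)-6-methylphenoxy]prop-2-ynoate | Cc1cc(OCc2ccccc2)cc(OCc2ccccc2)c1OC#CC(=O)OCc1ccccc1 | intermediate
12 | 4-hydroxy-6-methyl-2H-pyran-2-one (triacetic acid lactone) | Cc1cc(O)cc(=O)o1 | starting material
13 | 4-(benzyloxy)-6-methyl-2H-pyran-2-one | Cc1cc(OCc2ccccc2)cc(=O)o1 | intermediate
14 | benzyl 8-(benzyloxy)-5-[2,4-bis(benzyloxy)-6-methylphenoxy]-1-methyl-3-oxo-2-oxabicyclo[2.2.2]octa-5,7-diene-6-carboxylate (racemic, one enantiomer drawn) | O=C1O[C@@]2(C)C=C(OCc3ccccc3)[C@@H]1C(Oc1c(C)cc(OCc3ccccc3)cc1OCc1ccccc1)=C2C(=O)OCc1ccccc1 | intermediate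
15 | benzyl 4-(benzyloxy)-2-[2,4-bis(benzyloxy)-6-methylphenoxy]-6-methylbenzoate | Cc1cc(OCc2ccccc2)cc(Oc2c(C)cc(OCc3ccccc3)cc2OCc2ccccc2)c1C(=O)OCc1ccccc1 | intermediate
16 | 2-(2,4-dihydroxy-6-methylphenoxy)-4-hydroxy-6-methylbenzoic acid | Cc1cc(O)cc(Oc2c(C)cc(O)cc2O)c1C(=O)O | intermediate
17 | 2-(2,4-dihydroxy-6-methylphenoxy)-4-hydroxy-6-methylbenzoic trifluoroacetic anhydride | Cc1cc(O)cc(Oc2c(C)cc(O)cc2O)c1C(=O)OC(=O)C(F)(F)F | intermediate
18 | 3,8-dihydroxy-1,6-dimethyl-11H-dibenzo[b,e][1,4]dioxepin-11-one | Cc1cc(O)cc2c1C(=O)Oc1cc(O)cc(C)c1O2 | intermediate
19 | 3-methylbut-2-enoic acid | CC(C)=CC(=O)O | starting material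
20 | 3,8-dihydroxy-1,6-dimethyl-7-(3-methylbut-2-enoyl)-11H-dibenzo[b,e][1,4]dioxepin-11-one | Cc1cc(O)cc2c1C(=O)Oc1cc(O)c(C(=O)C=C(C)C)c(C)c1O2 | intermediate
21 | deformyl-mollicellin A (3-hydroxy-1,6-dimethyl depsidone with a 2,2-dimethyl-2,3-dihydro-4H-pyran-4-one fused at b3 and b4) | Cc1cc(O)cc2c1C(=O)Oc1cc3c(c(C)c1O2)C(=O)CC(C)(C)O3 | intermediate
22 | 4-[chloro(methoxy)methyl] derivative of 21 (racemic, one enantiomer drawn) | Cc1cc(O)c([C@@H](Cl)OC)c2c1C(=O)Oc1cc3c(c(C)c1O2)C(=O)CC(C)(C)O3 | intermediate
23 | mollicellin A | Cc1cc(O)c(C=O)c2c1C(=O)Oc1cc3c(c(C)c1O2)C(=O)CC(C)(C)O3 | target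

## Step count and risks

Total: 10 steps. Longest linear sequence: 9 steps (1 to 23 through steps 1–4 and 6–10); the pyrone branch adds step 5.

**Step 6 (key step).** The most likely failure is a cycloaddition slower than the thermal decay or oligomerisation of the push–pull alkyne. The aryloxy donor raises the alkyne LUMO and 2-pyrones are sluggish dienes, so 11 may be consumed before it is trapped; erosion of regiocontrol is a lesser concern. Fallback: keep alkyne 11 and the same two bonds, but replace the pyrone by a far more reactive acyclic diene, (3Z)-2,4-bis(trimethylsilyloxy)penta-1,3-diene F1, obtainable by double silylation of the corresponding 1,3-diketone. In toluene at 80–110 °C its terminal CH2 should bond to the aryloxy-bearing alkyne carbon and its methyl-bearing carbon to the ester-bearing one. This gives the racemic cyclohexadiene benzyl 2-[2,4-bis(benzyloxy)-6-methylphenoxy]-6-methyl-4,6-bis[(trimethylsilyl)oxy]cyclohexa-1,4-diene-1-carboxylate F2, which aromatises by loss of silanol on dilute HCl/THF work-up to benzyl 2-[2,4-bis(benzyloxy)-6-methylphenoxy]-4-hydroxy-6-methylbenzoate F3. Hydrogenolysis of F3 under the conditions of step 7 rejoins the route at 16.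

**Step 4.** Three processes threaten it: attack of lithium acetylide 10 on the ynoate just formed (conjugate addition or addition to the ester), competing metalation of the benzylic positions, and hydration of the electron-rich alkyne on work-up or on silica. Fallback: set out from 7 with the same elimination and exchange, but protonate with methanol and isolate the terminal alkynyl ether 1,5-bis(benzyloxy)-2-(ethynyloxy)-3-methylbenzene F4. The carboxyl carbon is then introduced by catalytic carboxylative benzylation (CO2 at 1 atm, Cs2CO3, AgI cat., benzyl bromide, DMF, rt). The C–C bond is formed with CO2 to give an unreactive carboxylate that is O-benzylated in the same flask, which returns to 11.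

**Step 9.** The likely failure is acylation at the wrong oxygen or carbon: esterification or C-acylation on ring A at its free a3 phenol, beside the wanted b4 acylation. Conjugate alkylation leading to a 4,4-dimethyl-dihydrocoumarin is a second possibility. The b2/b4 orientation rests on innate preference and is not corrected by the fallback. Fallback: set out from 18 and cap the more acidic a3 hydroxyl (para to the lactone carbonyl) by selective methylation with one equivalent of MeI and KHCO3 in DMF, giving 8-hydroxy-3-methoxy-1,6-dimethyl-11H-dibenzo[b,e][1,4]dioxepin-11-one F5. The annulation with 19 in P2O5/MeSO3H then has a single phenol to follow and should give the a3 methyl ether of 21 F6. BBr3 in CH2Cl2 (−78 to 0 °C) cleaves the methyl ether, any ring-opened hydroxy enone reclosing on work-up, and returns to 21.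

**Step 10.** The likely failure is poor regioselectivity: formylation at a2, which is para to the a5 ether oxygen and electronically competitive, instead of or beside a4. Fallback (halogen blocking): set out from 21 and brominate with one equivalent of NBS in CH2Cl2 at 0 °C. The halogen is expected at a2 for the same electronic reason, giving the a2-bromo derivative of 21 F7. Formylation with Cl2CHOMe/TiCl4 can then only take a4, giving a2-bromo-mollicellin A F8. Reductive debromination with zerovalent palladium and formate (Pd(OAc)2, PPh3, HCO2H, Et3N, DMF, 60 °C), which tolerates the aldehyde and avoids nucleophilic base, returns to 23.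

## Further compounds

F1 | step 6 | (3Z)-2,4-bis(trimethylsilyloxy)penta-1,3-diene | C=C(O[Si](C)(C)C)/C=C(/C)O[Si](C)(C)C
F2 | step 6 | benzyl 2-[2,4-bis(benzyloxy)-6-methylphenoxy]-6-methyl-4,6-bis[(trimethylsilyl)oxy]cyclohexa-1,4-diene-1-carboxylate (racemic, one enantiomer drawn) | C[C@]1(O[Si](C)(C)C)C=C(O[Si](C)(C)C)CC(Oc2c(C)cc(OCc3ccccc3)cc2OCc2ccccc2)=C1C(=O)OCc1ccccc1
F3 | step 6 | benzyl 2-[2,4-bis(benzyloxy)-6-methylphenoxy]-4-hydroxy-6-methylbenzoate | Cc1cc(O)cc(Oc2c(C)cc(OCc3ccccc3)cc2OCc2ccccc2)c1C(=O)OCc1ccccc1
F4 | step 4 | 1,5-bis(benzyloxy)-2-(ethynyloxy)-3-methylbenzene | Cc1cc(OCc2ccccc2)cc(OCc2ccccc2)c1OC#C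
F5 | step 9 | 8-hydroxy-3-methoxy-1,6-dimethyl-11H-dibenzo[b,e][1,4]dioxepin-11-one | Cc1cc(OC)cc2c1C(=O)Oc1cc(O)cc(C)c1O2
F6 | step 9 | a3 methyl ether of 21 | Cc1cc(OC)cc2c1C(=O)Oc1cc3c(c(C)c1O2)C(=O)CC(C)(C)O3
F7 | step 10 | a2-bromo derivative of 21 | Cc1c(Br)c(O)cc2c1C(=O)Oc1cc3c(c(C)c1O2)C(=O)CC(C)(C)O3
F8 | step 10 | a2-bromo-mollicellin A | Cc1c(Br)c(O)c(C=O)c2c1C(=O)Oc1cc3c(c(C)c1O2)C(=O)CC(C)(C)O3
A1 | alternative 1 | mollicellin A a3-methyl ether | Cc1cc(OC)c(C=O)c2c1C(=O)Oc1cc3c(c(C)c1O2)C(=O)CC(C)(C)O3
A2 | alternative 1 | 2-[(7-hydroxy-2,2,5-trimethyl-4-oxo-3,4-dihydro-2H-chromen-6-yl)oxy]-3-iodo-6-methoxy-4-methylbenzaldehyde | Cc1cc(OC)c(C=O)c(Oc2c(C)c3c(cc2O)OC(C)(C)CC3=O)c1I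
A3 | alternative 2 | 4-hydroxy-2-methyl-6-[(trans-2-methyl-4,6-dioxocyclohexyl)oxy]benzoic acid (racemic, one enantiomer drawn) | Cc1cc(O)cc(O[C@@H]2[C@@H](C)CC(=O)CC2=O)c1C(=O)O
A4 | alternative 2 | 4-hydroxy-2-methyl-6-(2-oxopropoxy)benzoic acid | Cc1cc(O)cc(OCC(C)=O)c1C(=O)O
A5 | alternative 3 | 8-(benzyloxy)-3-hydroxy-1,6-dimethyl-4-({[tri(propan-2-yl)silyl]oxy}methyl)-11H-dibenzo[b,e][1,4]dioxepin-11-one | Cc1cc(O)c(CO[Si](C(C)C)(C(C)C)C(C)C)c2c1C(=O)Oc1cc(OCc3ccccc3)cc(C)c1O2
A6 | alternative 3 | 5-(benzyloxy)-3-methyl-2-[(3-{[tri(propan-2-yl)silyl]oxy}prop-1-yn-1-yl)oxy]phenyl 2-diazo-4-methyl-3-oxopent-4-enoate | C=C(C)C(=O)C(=[N+]=[N-])C(=O)Oc1cc(OCc2ccccc2)cc(C)c1OC#CCO[Si](C(C)C)(C(C)C)C(C)C
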